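## Structural features

The target (C31H22O10) is a biflavonoid ether. One half is a (2S)-flavanone of the sakuranetin type (ring A: 5-hydroxy-7-methoxy benzo ring; ring C: dihydropyranone; ring B: 1,4-phenylene). The other half is kaempferol (ring D: 5,7-dihydroxy benzo ring; ring E: pyran-4-one; ring F: 4-hydroxyphenyl), and the two are joined only by an ether from C4' of ring B to C3 of ring E. That ether oxygen sits on an enolic carbon wedged between the C2 aryl group and the C4 carbonyl of ring E, so it is hindered and weakly nucleophilic. The only stereocentre is C2 of ring C, which is benzylic, oxygen-bearing and β to the C4 ketone, with no neighbouring stereocentre to relay from. It is fragile: base, and in principle a strong Lewis acid, can open ring C by retro-oxa-Michael reaction to the achiral chalcone, and the free flavonol is a polyphenol whose anion is cleaved oxidatively in air. The real difficulties are to create C2 in one absolute configuration without passing through a chalcone, to forge the hindered C3–O–aryl bond, and to finish with one methyl ether (C7 of ring A) among five free phenols. The key step exploits the fact that O1 and C4 of ring C are attached to adjacent carbons of ring A (C8a and C4a), so O1–C8a–C4a–C4 is the skeleton of a salicylaldehyde. Ionised as its acetal, this is a C4-oxygenated ortho-quinone methide that lacks only C2 and C3, the two alkene carbons of a ring B styrene.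

## Logic of the disconnections

**18 ⇒ 17.** Four O–C bonds are cut: three O–benzyl bonds on rings D and F and the O–methyl bond at C5 of ring A. Benzyl is chosen because it survives base, ylide, dioxirane and Brønsted acid. The C5 methyl ether is accepted because it comes from a purchasable aldehyde and is the one methyl ether chelated to the C4 carbonyl. The demand is one Lewis-acid operation that removes all four groups yet spares the C7 methyl ether, the diaryl ether and C2.

**17 ⇒ 16.** The C4 carbonyl is taken back to a secondary alcohol. This puts C4 at the oxidation level the ring-forming step can deliver. The forward oxidation must be non-basic so that ring C cannot open, and it removes the C4 centre, so the C4 epimer ratio in 16 is irrelevant.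

**16 ⇒ 15.** The C4–OH bond is exchanged for the C4–O-methyl bond that the key step produces. The forward step is an SN1 exchange at a carbon benzylic to the electron-rich ring A. It needs mild acid and much water so that the cation is captured and neither eliminates nor alkylates another arene.

**15 ⇒ 10 + 11 + 12 (through 13 and 14).** C3–C4 and O1–C2 are cut, which removes ring C and both of its stereocentres. Ring A becomes a small aldehyde, C4 with its oxygen comes from that aldehyde and an ortho ester, and the rest of the molecule becomes a single styrene. This is the largest simplification in the plan, and no chalcone or base is involved. The forward step must control the absolute configuration at C2 with a chiral counter-anion. Because C2 is set relative to C4, it must also be diastereoselective, or allow the cis adduct to be purified, before C4 is erased.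

**10 ⇒ 9.** The vinyl C=C bond is cut back to an aldehyde. The aldehyde is what makes the ether-forming step possible, and the styrene is then one olefination away. The ylide must attack only the formyl group and not the pyranone.

**9 ⇒ 7 + 8.** The C4'–O bond of ring B is cut. The para formyl group of 8 activates fluoride displacement, so the hindered enolic oxygen of 7 can be arylated without a metal. All other oxygens of 7 must be capped, and air must be excluded.

**7 ⇒ 5 (through 6).** The C3–O bond of ring E is cut. Oxidising the flavone at C3 replaces a one-pot alkaline peroxide oxidation of 4, which is unsuitable here because 2'-hydroxychalcones with a 6'-alkoxy group are diverted to aurones. The oxidant must epoxidise an electron-poor enol-ether double bond without attacking the benzylic ether positions.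

**5 ⇒ 4.** The O1–C2 bond of ring E is cut and the C2=C3 unsaturation removed, giving an open 2'-hydroxychalcone. The forward step must cyclise and dehydrogenate in one operation.

**4 ⇒ 2 + 3.** The Cα=Cβ bond of the enone is cut, giving an acetophenone and a non-enolisable aldehyde. The forward aldol condensation needs one free, chelated ortho hydroxyl and all other phenols protected.

**2 ⇒ 1.** Two O–benzyl bonds are cut. The forward step relies on the ortho hydroxyl that is hydrogen-bonded to the ketone staying unalkylated.

## Other disconnections considered

Alternative 1: The cut runs through ring B itself, at C2'–C3' and C4'–C5'. The 1,4-phenylene ring would be assembled from methyl coumalate A1 and the ynol ether A2, 5,7-bis(benzyloxy)-2-[4-(benzyloxy)phenyl]-3-(ethynyloxy)chromen-4-one.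
- **Forward step:** inverse-electron-demand Diels–Alder addition of the electron-rich alkyne to the electron-poor 2-pyranone, then decarboxylative cycloreversion, to give the para-substituted benzoate A3, methyl 4-[5,7-bis(benzyloxy)-2-(4-benzyloxyphenyl)-4-oxochromen-3-yloxy]benzoate.
- **In favour:** the para relationship of ester and ether follows from the polarisation of both partners, the hindered flavonol oxygen never has to attack an arene, and the conditions are neutral. On these mechanistic points it is the better plan.
- **Against:** A2 would have to be made from 7 through a dihalovinyl ether and an excess of organolithium base, which the pyranone is unlikely to tolerate. Aryl ynol ethers also hydrate and oligomerise easily. A3 arrives at the ester oxidation level, so reduction and reoxidation are needed to reach 9.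
- **Comparison:** structurally it ends where step 5 ends and is equal in what it delivers. It would spend about four operations where the chosen plan spends one, so it is worse on step economy. It does not address C2 of ring C.

Alternative 2: The cut is made in ring E at C4–C4a and O1–C2. This separates unprotected phloroglucinol A4 from the α-aryloxy β-keto ester A5, ethyl 3-[4-(benzyloxy)phenyl]-2-(4-bromophenoxy)-3-oxopropanoate.
- **Forward step:** heating the two would expel the ester alcohol to give an acylketene, C-acylate A4 and cyclodehydrate to 2-(4-benzyloxyphenyl)-3-(4-bromophenoxy)-5,7-dihydroxychromen-4-one A6.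
- **In favour:** rings D and E, the 2-aryl group and the 3-aryloxy group appear in one operation. The ether oxygen is introduced earlier by simple alkylation of a phenoxide with an α-halo keto ester. Neither the dioxirane oxidation nor the hot-base substitution is needed. In convergence and in ease of making the C3–O–aryl bond it is the better plan, and the aryl bromide of A6 is a more versatile handle than the aldehyde of 9.
- **Against:** thermal condensations of this kind need temperatures above 200 °C, the α-substituent slows acylketene formation, coumarin formation through the other carbonyl competes, and the benzyl ether may not survive hot polyphenol. A6 still needs 7-O-protection and a vinylation by cross-coupling before it can enter step 7 as an analogue of 10.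
- **Comparison:** counting the preparation of A5, the number of operations to the styrene is about the same as steps 1 to 6, so step economy is equal. The stereocentre is again left to step 7.

Alternative 3: Here C3 of ring E is excised (C2–C3 and C3–C4). This leaves the silyl enol ether A7, 4,6-bis(benzyloxy)-2-[4-(benzyloxy)phenyl]-3-(trimethylsilyloxy)-1-benzofuran, and the chlorodiazirine A8, 3-(4-bromophenoxy)-3-chloro-3H-diazirine, as carrier of the missing carbon with its aryloxy group.
- **Forward step:** decomposition of A8 would release an aryloxychlorocarbene that cyclopropanates the C2=C3 bond of A7. Loss of chloride and of the silyl group would open the cyclopropane and expand the furan to the pyranone A9, 5,7-bis(benzyloxy)-2-(4-benzyloxyphenyl)-3-(4-bromophenoxy)chromen-4-one.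
- **In favour:** C3 is delivered with oxygen and aryl group attached, so neither a C3 oxidation nor an O-arylation is needed. The benzofuranone manifold, into which 6'-alkoxy chalcones fall naturally, becomes an asset. Conditions are near neutral. In bonds formed per operation it is the most economical idea of the four.
- **Against:** oxygen-substituted chlorocarbenes are stabilised and weakly electrophilic, and the aromatic furan A7 is a reluctant partner. A8 must be made by oxidation of an isouronium salt (Graham reaction) and is potentially explosive. The benzofuranone needs three or four steps of its own, and bromide-to-vinyl conversion still follows.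
- **Comparison:** on mechanism it is the most speculative plan, and on step count it is longer than steps 1 to 6. Like the others it leaves the stereocentre untouched.

All three are different ways to the aryl ether half (compounds 9 and 10). None replaces the ring C construction of the chosen plan.

Key step: step 7

Assumption: the sense of induction of the confined chiral acid in step 7 cannot be predicted, so the catalyst antipode that leads to the (2S,4S) adduct is chosen in a trial run; 16 is carried as a C4 epimer mixture because step 9 removes that centre.

Step 1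
Reactants: 1 2',4',6'-trihydroxyacetophenone
Product: 2 1-[2,4-bis(benzyloxy)-6-hydroxyphenyl]ethan-1-one
Conditions: BnBr (2.1 equiv), K2CO3, DMF, 0 °C → rt
Reagents that add atoms: benzyl bromide, BrCc1ccccc1
Why: Williamson etherification; the para hydroxyl and one ortho hydroxyl are alkylated, while the remaining ortho hydroxyl is held in a hydrogen bond to the ketone and stays free for the later ring closure.

Step 2
Reactants: 2 1-[2,4-bis(benzyloxy)-6-hydroxyphenyl]ethan-1-one; 3 4-(benzyloxy)benzaldehyde
Product: 4 (E)-1-[2,4-bis(benzyloxy)-6-hydroxyphenyl]-3-[4-(benzyloxy)phenyl]prop-2-en-1-one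
Conditions: KOH (50% aq.), EtOH/THF, rt
Reagents that add atoms: none
Why: Claisen–Schmidt aldol condensation; the enolate of 2 adds to the non-enolisable aldehyde 3 and E1cB dehydration should give the (E)-enone.

Step 3
Reactants: 4 (E)-1-[2,4-bis(benzyloxy)-6-hydroxyphenyl]-3-[4-(benzyloxy)phenyl]prop-2-en-1-one
Product: 5 5,7-bis(benzyloxy)-2-[4-(benzyloxy)phenyl]-4H-chromen-4-one
Conditions: I2 (10 mol %), DMSO, 130 °C
Reagents that add atoms: none
Why: Iodine-catalysed oxidative cyclisation of a 2'-hydroxychalcone (oxa-Michael closure, α-iodination, loss of HI, reoxidation of iodide by DMSO); it is used in place of an Algar–Flynn–Oyamada oxidation, which a 6'-alkoxy chalcone diverts to the aurone.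

Step 4
Reactants: 5 5,7-bis(benzyloxy)-2-[4-(benzyloxy)phenyl]-4H-chromen-4-one
Product: 7 5,7-bis(benzyloxy)-2-[4-(benzyloxy)phenyl]-3-hydroxy-4H-chromen-4-one, via flavone 2,3-epoxide 6 (not isolated)
Conditions: DMDO (acetone solution, excess), CH2Cl2, 0 °C → rt, dark; then TsOH·H2O (cat.), CH2Cl2, rt
Reagents that add atoms: dimethyldioxirane, CC1(C)OO1
Why: Dioxirane epoxidation of the enol-ether-like C2=C3 bond under neutral conditions, then acid-catalysed opening at C2 (cation stabilised by O1 and the aryl group) and loss of H3 to give the 3-hydroxypyranone; this is the established flavone-to-flavonol oxidation.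

Step 5
Reactants: 7 5,7-bis(benzyloxy)-2-[4-(benzyloxy)phenyl]-3-hydroxy-4H-chromen-4-one; 8 4-fluorobenzaldehyde
Product: 9 4-({5,7-bis(benzyloxy)-2-[4-(benzyloxy)phenyl]-4-oxo-4H-chromen-3-yl}oxy)benzaldehyde
Conditions: Cs2CO3, DMSO, 100 °C, Ar
Reagents that add atoms: none
Why: Nucleophilic aromatic substitution by addition–elimination; the caesium flavonolate adds para to the formyl group, which stabilises the Meisenheimer intermediate, and fluoride leaves; O3 is the only free oxygen, and argon suppresses oxidative cleavage of the flavonolate.

Step 6
Reactants: 9 4-({5,7-bis(benzyloxy)-2-[4-(benzyloxy)phenyl]-4-oxo-4H-chromen-3-yl}oxy)benzaldehyde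
Product: 10 5,7-bis(benzyloxy)-2-[4-(benzyloxy)phenyl]-3-(4-vinylphenoxy)-4H-chromen-4-one
Conditions: Ph3PCH3Br (1.3 equiv), KOtBu (1.2 equiv), THF, 0 °C → rt
Reagents that add atoms: methyltriphenylphosphonium bromide, C[P+](c1ccccc1)(c1ccccc1)c1ccccc1.[Br-]
Why: Wittig methylenation; the aldehyde is far more electrophilic than the vinylogous-ester carbonyl of the pyranone, so a small excess of ylide at low temperature should convert the formyl group only.

Step 7
Reactants: 10 5,7-bis(benzyloxy)-2-[4-(benzyloxy)phenyl]-3-(4-vinylphenoxy)-4H-chromen-4-one; 11 2-hydroxy-4,6-dimethoxybenzaldehyde; 12 trimethyl orthoformate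
Product: 15 5,7-bis(benzyloxy)-2-[4-(benzyloxy)phenyl]-3-{4-[(2S,4S)-4,5,7-trimethoxychroman-2-yl]phenoxy}-4H-chromen-4-one, via dimethyl acetal 13 (not isolated), via methoxy ortho-quinone methide 14 (not isolated)
Conditions: 11 (1.3 equiv), 12 (2.5 equiv), confined chiral BINOL-derived N-triflyl imidodiphosphorimidate acid (5 mol %), CH2Cl2, rt; then 10, −40 → −20 °C; Et3N quench; chromatography on Et3N-deactivated silica
Reagents that add atoms: none
Why: Proposed new method: the acid catalyses acetal exchange between 11 and 12 to give 13 and ionises it, with loss of methanol, to the ortho-hydroxyaryl oxocarbenium ion (O-protonated 14), held as a contact ion pair in the pocket of the chiral anion; the terminal alkene carbon of 10 attacks the cationic carbon (C3–C4), and the benzylic cation so formed, stabilised by the para aryloxy oxygen, is trapped by the phenolic oxygen (O1–C2), which returns the proton to the catalyst. The closest known reaction types are the achiral acid-catalysed condensation of salicylaldehydes, orthoformates and styrenes to 2-aryl-4-alkoxychromans and the chiral phosphoric acid catalysed (4+2) cycloadditions of ortho-quinone methides with styrenes; confined imidodiphosphorimidate anions are known to control additions of alkenes and dienes to oxocarbenium ions, but this acetal-derived enantioselective variant is new. Ring C closes in a stepwise polar (4+2) mode: intermolecular C–C bond formation, then six-membered closure by O-capture of the cation through a chair-like transition state. C4 is set by the face of the oxocarbenium carbon that the anion leaves open (catalyst control); C2 is set in the ring closure, where aryl and methoxy groups both take equatorial positions (2,4-cis), so its absolute configuration follows from C4 and thus from the catalyst. Regioselectivity (aryl at C2, not C3) comes from the polarity of the styrene, and chemoselectivity from the electron-poor C2=C3 bond of the pyranone in 10, which does not compete with the vinyl group. Because a trans isomer formed with the same facial sense at C4 would carry the opposite configuration at C2, the cis adduct is purified before C4 is erased.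

Step 8
Reactants: 15 5,7-bis(benzyloxy)-2-[4-(benzyloxy)phenyl]-3-{4-[(2S,4S)-4,5,7-trimethoxychroman-2-yl]phenoxy}-4H-chromen-4-one
Product: 16 5,7-bis(benzyloxy)-2-[4-(benzyloxy)phenyl]-3-{4-[(2S)-4-hydroxy-5,7-dimethoxychroman-2-yl]phenoxy}-4H-chromen-4-one (mixture of C4 epimers)
Conditions: TsOH·H2O (cat.), THF/H2O (3:1), rt
Reagents that add atoms: water, O
Why: SN1 solvolysis; the C4 ether ionises readily because the cation is benzylic to the 5,7-dimethoxy ring A, and water in large excess captures it; C2 takes no part, and the C4 epimers converge in step 9.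

Step 9
Reactants: 16 5,7-bis(benzyloxy)-2-[4-(benzyloxy)phenyl]-3-{4-[(2S)-4-hydroxy-5,7-dimethoxychroman-2-yl]phenoxy}-4H-chromen-4-one
Product: 17 5,7-bis(benzyloxy)-2-[4-(benzyloxy)phenyl]-3-{4-[(2S)-5,7-dimethoxy-4-oxochroman-2-yl]phenoxy}-4H-chromen-4-one
Conditions: Dess–Martin periodinane, pyridine, CH2Cl2, 0 °C → rt
Reagents that add atoms: none
Why: Dess–Martin oxidation of a secondary benzylic alcohol by pentavalent iodine under buffered, non-basic conditions; ring C cannot open by retro-oxa-Michael reaction, so C2 should be preserved.

Step 10
Reactants: 17 5,7-bis(benzyloxy)-2-[4-(benzyloxy)phenyl]-3-{4-[(2S)-5,7-dimethoxy-4-oxochroman-2-yl]phenoxy}-4H-chromen-4-one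
Product: 18 5,7-dihydroxy-3-{4-[(2S)-5-hydroxy-7-methoxy-4-oxochroman-2-yl]phenoxy}-2-(4-hydroxyphenyl)-4H-chromen-4-one
Conditions: BCl3 (excess), C6HMe5, CH2Cl2, −78 → 0 °C; MeOH, then H2O
Reagents that add atoms: none
Why: Lewis-acid ether cleavage; BCl3 with pentamethylbenzene as cation scavenger removes the aryl benzyl ethers at low temperature, and on warming the C5 methyl ether, held in a six-membered boron chelate with the C4 carbonyl, is demethylated while the unchelated C7 methyl ether and the diaryl ether remain; no base is present, so C2 should be retained.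

## Compound list

1 | 2',4',6'-trihydroxyacetophenone (phloroacetophenone) | CC(=O)c1c(O)cc(O)cc1O | starting material
2 | 1-[2,4-bis(benzyloxy)-6-hydroxyphenyl]ethan-1-one | CC(=O)c1c(O)cc(OCc2ccccc2)cc1OCc1ccccc1 | intermediate
3 | 4-(benzyloxy)benzaldehyde | O=Cc1ccc(OCc2ccccc2)cc1 | starting material
4 | (E)-1-[2,4-bis(benzyloxy)-6-hydroxyphenyl]-3-[4-(benzyloxy)phenyl]prop-2-en-1-one | O=C(/C=C/c1ccc(OCc2ccccc2)cc1)c1c(O)cc(OCc2ccccc2)cc1OCc1ccccc1 | intermediate
5 | 5,7-bis(benzyloxy)-2-[4-(benzyloxy)phenyl]-4H-chromen-4-one | O=c1cc(-c2ccc(OCc3ccccc3)cc2)oc2cc(OCc3ccccc3)cc(OCc3ccccc3)c12 | intermediate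
6 | 5,7-bis(benzyloxy)-2-[4-(benzyloxy)phenyl]-2,3-epoxychroman-4-one (flavone 2,3-epoxide, racemic, cis-fused, not isolated) | O=C1C2OC2(c2ccc(OCc3ccccc3)cc2)Oc2cc(OCc3ccccc3)cc(OCc3ccccc3)c12 | intermediate
7 | 5,7-bis(benzyloxy)-2-[4-(benzyloxy)phenyl]-3-hydroxy-4H-chromen-4-one | O=c1c(O)c(-c2ccc(OCc3ccccc3)cc2)oc2cc(OCc3ccccc3)cc(OCc3ccccc3)c12 | intermediate
8 | 4-fluorobenzaldehyde | O=Cc1ccc(F)cc1 | starting material
9 | 4-({5,7-bis(benzyloxy)-2-[4-(benzyloxy)phenyl]-4-oxo-4H-chromen-3-yl}oxy)benzaldehyde | O=Cc1ccc(Oc2c(-c3ccc(OCc4ccccc4)cc3)oc3cc(OCc4ccccc4)cc(OCc4ccccc4)c3c2=O)cc1 | intermediate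
10 | 5,7-bis(benzyloxy)-2-[4-(benzyloxy)phenyl]-3-(4-vinylphenoxy)-4H-chromen-4-one | C=Cc1ccc(Oc2c(-c3ccc(OCc4ccccc4)cc3)oc3cc(OCc4ccccc4)cc(OCc4ccccc4)c3c2=O)cc1 | intermediate
11 | 2-hydroxy-4,6-dimethoxybenzaldehyde | COc1cc(O)c(C=O)c(OC)c1 | starting material
12 | trimethyl orthoformate | COC(OC)OC | starting material
13 | 2-(dimethoxymethyl)-3,5-dimethoxyphenol (dimethyl acetal of 11, not isolated) | COc1cc(O)c(C(OC)OC)c(OC)c1 | intermediate
14 | 3,5-dimethoxy-6-(methoxymethylidene)cyclohexa-2,4-dien-1-one (methoxy ortho-quinone methide, not isolated; reacts as its O-protonated form, the oxocarbenium ion paired with the catalyst anion; alkene geometry not defined) | COC=C1C(=O)C=C(OC)C=C1OC | intermediate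
15 | 5,7-bis(benzyloxy)-2-[4-(benzyloxy)phenyl]-3-{4-[(2S,4S)-4,5,7-trimethoxychroman-2-yl]phenoxy}-4H-chromen-4-one (2,4-cis) | COc1cc(OC)c2c(c1)O[C@H](c1ccc(Oc3c(-c4ccc(OCc5ccccc5)cc4)oc4cc(OCc5ccccc5)cc(OCc5ccccc5)c4c3=O)cc1)C[C@@H]2OC | intermediate
16 | 5,7-bis(benzyloxy)-2-[4-(benzyloxy)phenyl]-3-{4-[(2S)-4-hydroxy-5,7-dimethoxychroman-2-yl]phenoxy}-4H-chromen-4-one (C2 is S; C4 epimer mixture, C4 left unspecified) | COc1cc(OC)c2c(c1)O[C@H](c1ccc(Oc3c(-c4ccc(OCc5ccccc5)cc4)oc4cc(OCc5ccccc5)cc(OCc5ccccc5)c4c3=O)cc1)CC2O | intermediate
17 | 5,7-bis(benzyloxy)-2-[4-(benzyloxy)phenyl]-3-{4-[(2S)-5,7-dimethoxy-4-oxochroman-2-yl]phenoxy}-4H-chromen-4-one | COc1cc(OC)c2c(c1)O[C@H](c1ccc(Oc3c(-c4ccc(OCc5ccccc5)cc4)oc4cc(OCc5ccccc5)cc(OCc5ccccc5)c4c3=O)cc1)CC2=O | intermediate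
18 | 5,7-dihydroxy-3-{4-[(2S)-5-hydroxy-7-methoxy-4-oxochroman-2-yl]phenoxy}-2-(4-hydroxyphenyl)-4H-chromen-4-one (CNP0173006.1) | COc1cc(O)c2c(c1)O[C@H](c1ccc(Oc3c(-c4ccc(O)cc4)oc4cc(O)cc(O)c4c3=O)cc1)CC2=O | target

## Step count and risk assessment

Total step count: 10. Longest linear sequence: 10 steps (1 to 18); compounds 3, 8, 11 and 12 are purchased and enter directly. If 2 is bought instead of made, the count falls to 9.

**Step 7 (key step, proposed new method).** Three things are most likely to go wrong:
- The basic pyranone carbonyl of 10 and the released methanol may sequester the acid, so ionisation of 13 becomes slow.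
- Facial discrimination may be poor, because the highly stabilised cation can react outside a tight ion pair.
- Stereochemical purity may erode through reversible ionisation at C4 of the adduct, together with cationic oligomerisation of the styrene.

Fallback with known chemistry, setting out from 9 and returning at 17 (steps 6 to 9 are bypassed). Claisen–Schmidt condensation of 9 with commercial 1-(2-hydroxy-4,6-dimethoxyphenyl)ethanone (KOH, EtOH/THF, rt) should give the 2'-hydroxychalcone (E)-3-[4-({5,7-bis(benzyloxy)-2-[4-(benzyloxy)phenyl]-4-oxo-4H-chromen-3-yl}oxy)phenyl]-1-(2-hydroxy-4,6-dimethoxyphenyl)prop-2-en-1-one F1. Intramolecular oxa-Michael addition (NaOAc, EtOH, reflux, or a cinchona-derived bifunctional thiourea base for partial enantiocontrol) closes ring C to 17 together with its mirror image, the (2R)-flavanone F2. The two are separated by preparative HPLC on a polysaccharide chiral phase, and F2 can be recycled by base-mediated equilibration through F1.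

**Step 5.** The hindered, delocalised oxyanion may substitute sluggishly, and at the temperature then required base-induced oxidative degradation of the flavonolate can compete. Fallback from 7, returning at 9: O-arylation at room temperature with the diaryliodonium salt (4-formylphenyl)(2,4,6-trimethoxyphenyl)iodonium 4-methylbenzenesulfonate F3 and KOtBu in THF. F3 would be prepared in one pot from 4-iodobenzaldehyde, mCPBA, TsOH and 1,3,5-trimethoxybenzene. Ligand coupling at trivalent iodine transfers the electron-poor formylphenyl group to oxygen without a Meisenheimer intermediate and without heating.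

**Step 4.** Epoxidation of the electron-poor enone may be slow, so dioxirane C–H oxidation at the benzylic ether positions, with loss of benzyl groups, could compete. Fallback from 5, returning at 7: C3 lithiation with LiN(iPr)2 in THF at −78 °C, trapping with B(OMe)3 to give dimethyl {5,7-bis(benzyloxy)-2-[4-(benzyloxy)phenyl]-4-oxo-4H-chromen-3-yl}boronate F4, then oxidation of the C–B bond with H2O2/AcOH. This is polar C–H functionalisation in place of alkene oxidation.

**Step 10.** Three processes are the concern: Lewis-acid-promoted opening of ring C with epimerisation at C2, Friedel–Crafts C-benzylation of the electron-rich rings if cation scavenging is inefficient, and incomplete cleavage of the chelated methyl ether. Fallback from 17, returning at 18: hydrogenolysis (H2, Pd/C, EtOAc/THF, rt) removes the benzyl groups under neutral conditions to give 3-{4-[(2S)-5,7-dimethoxy-4-oxochroman-2-yl]phenoxy}-5,7-dihydroxy-2-(4-hydroxyphenyl)-4H-chromen-4-one F5. Its single chelated methyl ether is then cleaved with the mild halide Lewis acid MgI2·OEt2 (THF/toluene, warm), which acts only next to a carbonyl.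

**Step 8.** Elimination of the C4 cation to the flav-3-ene, and Friedel–Crafts self-condensation with ring A of a second molecule, compete with capture by water. Fallback from 15, returning at 17 and bypassing 16: direct oxidation with DDQ in CH2Cl2/pH 7 buffer at 0 °C. Hydride abstraction from the electron-rich benzylic ether carbon C4 gives the oxocarbenium ion, and water converts it to the ketone through the hemiketal. No new compound is made (F0).

## Further compounds

F1 | step 7 | (E)-3-[4-({5,7-bis(benzyloxy)-2-[4-(benzyloxy)phenyl]-4-oxo-4H-chromen-3-yl}oxy)phenyl]-1-(2-hydroxy-4,6-dimethoxyphenyl)prop-2-en-1-one | COc1cc(O)c(C(=O)/C=C/c2ccc(Oc3c(-c4ccc(OCc5ccccc5)cc4)oc4cc(OCc5ccccc5)cc(OCc5ccccc5)c4c3=O)cc2)c(OC)c1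
F2 | step 7 | 5,7-bis(benzyloxy)-2-[4-(benzyloxy)phenyl]-3-{4-[(2R)-5,7-dimethoxy-4-oxochroman-2-yl]phenoxy}-4H-chromen-4-one (enantiomer of 17) | COc1cc(OC)c2c(c1)O[C@@H](c1ccc(Oc3c(-c4ccc(OCc5ccccc5)cc4)oc4cc(OCc5ccccc5)cc(OCc5ccccc5)c4c3=O)cc1)CC2=O
F3 | step 5 | (4-formylphenyl)(2,4,6-trimethoxyphenyl)iodonium 4-methylbenzenesulfonate | COc1cc(OC)c([I+]c2ccc(C=O)cc2)c(OC)c1.Cc1ccc(S(=O)(=O)[O-])cc1
F4 | step 4 | dimethyl {5,7-bis(benzyloxy)-2-[4-(benzyloxy)phenyl]-4-oxo-4H-chromen-3-yl}boronate | COB(OC)c1c(-c2ccc(OCc3ccccc3)cc2)oc2cc(OCc3ccccc3)cc(OCc3ccccc3)c2c1=O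
F5 | step 10 | 3-{4-[(2S)-5,7-dimethoxy-4-oxochroman-2-yl]phenoxy}-5,7-dihydroxy-2-(4-hydroxyphenyl)-4H-chromen-4-one | COc1cc(OC)c2c(c1)O[C@H](c1ccc(Oc3c(-c4ccc(O)cc4)oc4cc(O)cc(O)c4c3=O)cc1)CC2=O
F0 | step 8 | none | none
A1 | alternative 1 | methyl coumalate (methyl 2-oxo-2H-pyran-5-carboxylate) | COC(=O)C1=COC(=O)C=C1
A2 | alternative 1 | 5,7-bis(benzyloxy)-2-[4-(benzyloxy)phenyl]-3-(ethynyloxy)chromen-4-one | C#COc1c(-c2ccc(OCc3ccccc3)cc2)oc2cc(OCc3ccccc3)cc(OCc3ccccc3)c2c1=O
A3 | alternative 1 | methyl 4-[5,7-bis(benzyloxy)-2-(4-benzyloxyphenyl)-4-oxochromen-3-yloxy]benzoate | COC(=O)c1ccc(Oc2c(-c3ccc(OCc4ccccc4)cc3)oc3cc(OCc4ccccc4)cc(OCc4ccccc4)c3c2=O)cc1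
A4 | alternative 2 | phloroglucinol (benzene-1,3,5-triol) | Oc1cc(O)cc(O)c1
A5 | alternative 2 | ethyl 3-[4-(benzyloxy)phenyl]-2-(4-bromophenoxy)-3-oxopropanoate (racemic) | CCOC(=O)C(Oc1ccc(Br)cc1)C(=O)c1ccc(OCc2ccccc2)cc1
A6 | alternative 2 | 2-(4-benzyloxyphenyl)-3-(4-bromophenoxy)-5,7-dihydroxychromen-4-one | Oc1cc(O)c2c(c1)oc(-c1ccc(OCc3ccccc3)cc1)c(Oc1ccc(Br)cc1)c2=O
A7 | alternative 3 | 4,6-bis(benzyloxy)-2-[4-(benzyloxy)phenyl]-3-(trimethylsilyloxy)-1-benzofuran | C[Si](C)(C)Oc1c(-c2ccc(OCc3ccccc3)cc2)oc2cc(OCc3ccccc3)cc(OCc3ccccc3)c12
A8 | alternative 3 | 3-(4-bromophenoxy)-3-chloro-3H-diazirine | ClC1(Oc2ccc(Br)cc2)N=N1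
A9 | alternative 3 | 5,7-bis(benzyloxy)-2-(4-benzyloxyphenyl)-3-(4-bromophenoxy)chromen-4-one | Brc1ccc(Oc2c(-c3ccc(OCc4ccccc4)cc3)oc3cc(OCc4ccccc4)cc(OCc4ccccc4)c3c2=O)cc1
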